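**Retrosynthetic overview**
1. The dihydrofuran ring is closed last but one, by forming the aryl ether bond O1–C7a: the C2 alkoxide of an open-chain 1,2-diaryl-3-aryloxypropan-1-ol displaces a fluorine on C7a of ring A (intramolecular SNAr, 5-exo).
2. Enabling feature: C7a of ring A is ortho to C3a (the carbon that carries C3) and flanked by the C7 methoxy group, so O1 on C2 reaches a C7a–F through a five-membered transition state. The 2,3-trans ring corresponds to the syn relationship of an open-chain aldol, so both stereocentres can be set acyclically and carried through a closure that breaks no bond at C2 or C3.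
3. Disconnections before the closure: CH2–OAr by Mitsunobu etherification with eugenol (this also removes the primary oxygen as a competitor); C2–C3 by an Evans syn-aldol between an arylacetyl oxazolidinone and protected vanillin.
4. Ring A: the C5 allyl group comes from sterically controlled C–H borylation/allylation of a 2-fluoro-3-methoxyphenylacetate; the fluorine is first a blocking group and later the leaving group.
5. Ring order: the three benzene rings are bought; the dihydrofuran ring (O1, C2, C3, C3a, C7a) is the only ring made.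

Key step: step 9

Assumption: 2-(2-fluoro-3-methoxyphenyl)acetic acid (compound 1) is taken as a catalogue building block, like the other starting materials.

Step 1
Reactants: 1 2-(2-fluoro-3-methoxyphenyl)acetic acid
Product: 2 methyl 2-(2-fluoro-3-methoxyphenyl)acetate
Conditions: MeOH, H2SO4 (cat.), reflux
Reagents that add atoms: methanol, CO
Why: Fischer esterification of an unhindered arylacetic acid should proceed cleanly and gives an ester that tolerates the C–H borylation and whose α-CH2 is too weakly acidic to be allylated in step 2.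

Step 2
Reactants: 2 methyl 2-(2-fluoro-3-methoxyphenyl)acetate
Product: 4 methyl 2-(5-allyl-2-fluoro-3-methoxyphenyl)acetate, via arylboronate 3 (not isolated)
Conditions: [Ir(cod)(OMe)]2 (cat.), 4,4'-di-tert-butyl-2,2'-bipyridine, B2pin2, THF, 80 °C; volatiles removed; then Pd(PPh3)4 (cat.), allyl bromide, CsF, THF, 65 °C
Reagents that add atoms: allyl bromide, C=CCBr
Why: Iridium-catalysed aromatic C–H borylation is sterically controlled and should pick C5, the only ring C–H of this 1,2,3-trisubstituted arene with no ortho substituent, after which Suzuki–Miyaura coupling of boronate 3 with the π-allylpalladium species from allyl bromide installs the allyl group para to fluorine.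

Step 3
Reactants: 4 methyl 2-(5-allyl-2-fluoro-3-methoxyphenyl)acetate
Product: 5 2-(5-allyl-2-fluoro-3-methoxyphenyl)acetic acid
Conditions: LiOH, THF/H2O, 0 °C to rt; then 1 M HCl
Reagents that add atoms: lithium hydroxide, [Li+].[OH-]
Why: Saponification of the methyl ester with LiOH at low temperature is a standard acyl substitution that should leave the aryl fluoride and the allyl group untouched.

Step 4
Reactants: 5 2-(5-allyl-2-fluoro-3-methoxyphenyl)acetic acid; 6 (4S)-4-benzyl-1,3-oxazolidin-2-one
Product: 8 (4S)-3-[2-(5-allyl-2-fluoro-3-methoxyphenyl)acetyl]-4-benzyl-1,3-oxazolidin-2-one, via mixed anhydride 7 (not isolated)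
Conditions: t-BuCOCl, Et3N, THF, −20 °C; then 6, LiCl, −20 °C to rt
Reagents that add atoms: none
Why: N-Acylation of the oxazolidinone through the mixed pivalic anhydride with LiCl/Et3N activation is the standard way to load an Evans auxiliary and does not touch its stereocentre.

Step 5
Reactants: 9 vanillin (4-hydroxy-3-methoxybenzaldehyde)
Product: 10 3-methoxy-4-(methoxymethoxy)benzaldehyde
Conditions: MOMCl, i-Pr2NEt, CH2Cl2, 0 °C to rt
Reagents that add atoms: chloromethyl methyl ether, COCCl
Why: O-Alkylation of the phenol gives a methoxymethyl ether that should withstand the boron aldol, hydride, Mitsunobu and strong-base steps and is removed by mild acid at the end.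

Step 6
Reactants: 8 (4S)-3-[2-(5-allyl-2-fluoro-3-methoxyphenyl)acetyl]-4-benzyl-1,3-oxazolidin-2-one; 10 3-methoxy-4-(methoxymethoxy)benzaldehyde
Product: 13 (4S)-3-[(2S,3S)-2-(5-allyl-2-fluoro-3-methoxyphenyl)-3-hydroxy-3-[3-methoxy-4-(methoxymethoxy)phenyl]propanoyl]-4-benzyl-1,3-oxazolidin-2-one, via boron enolate 11 (not isolated), via boron aldolate 12 (not isolated)
Conditions: Bu2BOTf, i-Pr2NEt, CH2Cl2, −78 to 0 °C; 10, −78 to 0 °C; then pH 7 buffer, MeOH, H2O2, 0 °C
Reagents that add atoms: none
Why: Evans syn-aldol reaction: the Z-boron enolate 11 reacts through a closed Zimmerman–Traxler chair on the face opposite the benzyl group of the (S)-auxiliary, which should set both stereocentres as (2S,3S), the syn pair that becomes C3 and C2 of the target.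

Step 7
Reactants: 13 (4S)-3-[(2S,3S)-2-(5-allyl-2-fluoro-3-methoxyphenyl)-3-hydroxy-3-[3-methoxy-4-(methoxymethoxy)phenyl]propanoyl]-4-benzyl-1,3-oxazolidin-2-one
Product: 14 (1S,2R)-2-(5-allyl-2-fluoro-3-methoxyphenyl)-1-[3-methoxy-4-(methoxymethoxy)phenyl]propane-1,3-diol
Conditions: LiBH4, MeOH (1 equiv), THF, 0 °C to rt
Reagents that add atoms: none
Why: Reductive cleavage of the imide with LiBH4 attacks the exocyclic carbonyl selectively, releases the auxiliary and gives the 1,3-diol without touching either stereocentre (the descriptor of the aryl-bearing carbon changes from S to R only because the CIP priorities change).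

Step 8
Reactants: 14 (1S,2R)-2-(5-allyl-2-fluoro-3-methoxyphenyl)-1-[3-methoxy-4-(methoxymethoxy)phenyl]propane-1,3-diol; 15 eugenol (4-allyl-2-methoxyphenol)
Product: 16 (1S,2R)-3-(4-allyl-2-methoxyphenoxy)-2-(5-allyl-2-fluoro-3-methoxyphenyl)-1-[3-methoxy-4-(methoxymethoxy)phenyl]propan-1-ol
Conditions: PPh3, DIAD, THF, 0 °C to rt
Reagents that add atoms: none
Why: Mitsunobu etherification should engage the less hindered primary hydroxyl with the phenol (pKa about 10) and leave the secondary benzylic hydroxyl free, so no stereocentre is inverted and the primary oxygen can no longer compete in the ring closure.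

Step 9
Reactants: 16 (1S,2R)-3-(4-allyl-2-methoxyphenoxy)-2-(5-allyl-2-fluoro-3-methoxyphenyl)-1-[3-methoxy-4-(methoxymethoxy)phenyl]propan-1-ol
Product: 18 (2S,3R)-5-allyl-3-[(4-allyl-2-methoxyphenoxy)methyl]-7-methoxy-2-[3-methoxy-4-(methoxymethoxy)phenyl]-2,3-dihydro-1-benzofuran, via potassium alkoxide 17 (not isolated)
Conditions: KN(SiMe3)2 (1.05 equiv), 18-crown-6, THF, 0 °C, then 65 °C
Reagents that add atoms: none
Why: Deprotonation of the C2 hydroxyl gives alkoxide 17, whose oxygen adds to the fluorine-bearing carbon C7a of ring A and expels fluoride in an addition–elimination nucleophilic aromatic substitution that forms the O1–C7a bond. The closest known reaction type is the base-mediated intramolecular SNAr etherification of non-activated 2-(2-fluoroaryl)ethanols to 2,3-dihydrobenzofurans. The dihydrofuran ring (O1, C2, C3, C3a, C7a) closes in the 5-exo-trig mode, the attacked C7a=C7 π bond lying outside the new ring. No stereocentre is created: C2 and C3 keep the syn relationship fixed by the aldol of step 6, which becomes 2,3-trans in the ring because neither the C2–O1 bond nor any bond at C3 is broken. The step needs chemoselectivity for substitution at C7a over loss of the eugenoxide by fragmentation and over allyl-to-propenyl migration; this should be secured by the single fluorine ortho to the side chain with inductive withdrawal from the neighbouring C7 methoxy group, by the primary oxygen already being capped as the aryl ether, and by using one equivalent of a hindered amide base so that only the alkoxide, too weak a base to deprotonate the allylic positions quickly, is present on heating.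

Step 10
Reactants: 18 (2S,3R)-5-allyl-3-[(4-allyl-2-methoxyphenoxy)methyl]-7-methoxy-2-[3-methoxy-4-(methoxymethoxy)phenyl]-2,3-dihydro-1-benzofuran
Product: 19 4-[(2S,3R)-5-allyl-3-[(4-allyl-2-methoxyphenoxy)methyl]-7-methoxy-2,3-dihydro-1-benzofuran-2-yl]-2-methoxyphenol
Conditions: HCl (2 M aq., cat.), MeOH/THF, 40 °C
Reagents that add atoms: none
Why: Acid-catalysed acetal exchange with methanol removes the methoxymethyl group as dimethoxymethane under conditions too mild to ionise the benzylic C2–O1 ether or to add to the allyl groups, so both stereocentres should be kept.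

**Compound list**
1 | 2-(2-fluoro-3-methoxyphenyl)acetic acid | OC(=O)Cc1cccc(OC)c1F | starting material
2 | methyl 2-(2-fluoro-3-methoxyphenyl)acetate | COC(=O)Cc1cccc(OC)c1F | intermediate
3 | methyl 2-[2-fluoro-3-methoxy-5-(4,4,5,5-tetramethyl-1,3,2-dioxaborolan-2-yl)phenyl]acetate | COC(=O)Cc1cc(B2OC(C)(C)C(C)(C)O2)cc(OC)c1F | intermediate
4 | methyl 2-(5-allyl-2-fluoro-3-methoxyphenyl)acetate | COC(=O)Cc1cc(CC=C)cc(OC)c1F | intermediate
5 | 2-(5-allyl-2-fluoro-3-methoxyphenyl)acetic acid | OC(=O)Cc1cc(CC=C)cc(OC)c1F | intermediate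
6 | (4S)-4-benzyl-1,3-oxazolidin-2-one | O=C1OC[C@H](Cc2ccccc2)N1 | starting material
7 | 2-(5-allyl-2-fluoro-3-methoxyphenyl)acetic pivalic anhydride | CC(C)(C)C(=O)OC(=O)Cc1cc(CC=C)cc(OC)c1F | intermediate
8 | (4S)-3-[2-(5-allyl-2-fluoro-3-methoxyphenyl)acetyl]-4-benzyl-1,3-oxazolidin-2-one | O=C1OC[C@H](Cc2ccccc2)N1C(=O)Cc3cc(CC=C)cc(OC)c3F | intermediate
9 | vanillin (4-hydroxy-3-methoxybenzaldehyde) | COc1cc(C=O)ccc1O | starting material
10 | 3-methoxy-4-(methoxymethoxy)benzaldehyde | COCOc1ccc(C=O)cc1OC | intermediate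
11 | (Z)-dibutylboron enolate of imide 8 | CCCCB(CCCC)O/C(=C\c1cc(CC=C)cc(OC)c1F)N2C(=O)OC[C@@H]2Cc3ccccc3 | intermediate
12 | O-dibutylboryl aldolate of compound 13 | O=C1OC[C@H](Cc2ccccc2)N1C(=O)[C@@H](c3cc(CC=C)cc(OC)c3F)[C@H](OB(CCCC)CCCC)c4ccc(OCOC)c(OC)c4 | intermediate
13 | (4S)-3-[(2S,3S)-2-(5-allyl-2-fluoro-3-methoxyphenyl)-3-hydroxy-3-[3-methoxy-4-(methoxymethoxy)phenyl]propanoyl]-4-benzyl-1,3-oxazolidin-2-one | O=C1OC[C@H](Cc2ccccc2)N1C(=O)[C@@H](c3cc(CC=C)cc(OC)c3F)[C@H](O)c4ccc(OCOC)c(OC)c4 | intermediate
14 | (1S,2R)-2-(5-allyl-2-fluoro-3-methoxyphenyl)-1-[3-methoxy-4-(methoxymethoxy)phenyl]propane-1,3-diol | OC[C@@H](c1cc(CC=C)cc(OC)c1F)[C@H](O)c2ccc(OCOC)c(OC)c2 | intermediate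
15 | eugenol (4-allyl-2-methoxyphenol) | C=CCc1ccc(O)c(OC)c1 | starting material
16 | (1S,2R)-3-(4-allyl-2-methoxyphenoxy)-2-(5-allyl-2-fluoro-3-methoxyphenyl)-1-[3-methoxy-4-(methoxymethoxy)phenyl]propan-1-ol | C=CCc1ccc(OC[C@@H](c2cc(CC=C)cc(OC)c2F)[C@H](O)c3ccc(OCOC)c(OC)c3)c(OC)c1 | intermediate
17 | potassium (1S,2R)-3-(4-allyl-2-methoxyphenoxy)-2-(5-allyl-2-fluoro-3-methoxyphenyl)-1-[3-methoxy-4-(methoxymethoxy)phenyl]propan-1-olate | C=CCc1ccc(OC[C@@H](c2cc(CC=C)cc(OC)c2F)[C@H]([O-])c3ccc(OCOC)c(OC)c3)c(OC)c1.[K+] | intermediate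
18 | (2S,3R)-5-allyl-3-[(4-allyl-2-methoxyphenoxy)methyl]-7-methoxy-2-[3-methoxy-4-(methoxymethoxy)phenyl]-2,3-dihydro-1-benzofuran | C=CCc1ccc(OC[C@H]2c3cc(CC=C)cc(OC)c3O[C@@H]2c4ccc(OCOC)c(OC)c4)c(OC)c1 | intermediate
19 | 4-[(2S,3R)-5-allyl-3-[(4-allyl-2-methoxyphenoxy)methyl]-7-methoxy-2,3-dihydro-1-benzofuran-2-yl]-2-methoxyphenol | C=CCc1ccc(OC[C@H]2c3cc(CC=C)cc(OC)c3O[C@@H]2c2ccc(O)c(OC)c2)c(OC)c1 | target

**Step count and risks**
Total step count: 10. Longest linear sequence: 9 steps (steps 1–4 and 6–10).

The three steps most likely to fail: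

Step 9 (ring closure). The alkoxide may fragment (C2–C3 cleavage with loss of the eugenoxide), or the allyl double bonds may migrate into conjugation, faster than the electron-rich fluoroarene is substituted. The fallback changes the order of events so that the ring is closed before the eugenyl ether exists. It sets out from diol 14. Tritylation of the primary hydroxyl (TrCl, Et3N, DMAP, CH2Cl2) would give (1S,2R)-2-(5-allyl-2-fluoro-3-methoxyphenyl)-1-[3-methoxy-4-(methoxymethoxy)phenyl]-3-(trityloxy)propan-1-ol F1. The same SNAr closure (KN(SiMe3)2, 18-crown-6, THF, 65 °C) would then give (2S,3R)-5-allyl-7-methoxy-2-[3-methoxy-4-(methoxymethoxy)phenyl]-3-[(trityloxy)methyl]-2,3-dihydro-1-benzofuran F2. This substrate has no aryloxide leaving group and only one allyl group, so it can be heated harder. Detritylation (TsOH cat., MeOH/CH2Cl2, 0 °C) would give [(2S,3R)-5-allyl-7-methoxy-2-[3-methoxy-4-(methoxymethoxy)phenyl]-2,3-dihydro-1-benzofuran-3-yl]methanol F3. Mitsunobu etherification of this alcohol with eugenol 15 (PPh3, DIAD, THF) would come back to the route at compound 18.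

Step 8 (Mitsunobu etherification). Chemoselectivity between the two hydroxyls may be lost: activation of the benzylic secondary hydroxyl would lead to elimination or oxetane formation. The fallback is a two-step Williamson sequence from diol 14. Selective sulfonylation of the primary hydroxyl (TsCl, pyridine, CH2Cl2, 0 °C) would give (2R,3S)-2-(5-allyl-2-fluoro-3-methoxyphenyl)-3-hydroxy-3-[3-methoxy-4-(methoxymethoxy)phenyl]propyl 4-methylbenzenesulfonate F4. SN2 displacement with eugenol 15 (K2CO3, DMF, 60 °C) would come back to the route at compound 16.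

Step 2 (one-pot borylation/allylation). The boronate may protodeboronate, or the new allyl double bond may migrate into conjugation under palladium hydride conditions and give a propenyl isomer that is hard to separate. The fallback sets out from ester 2: the borylation is run as before and boronate 3 is isolated. Copper-mediated iododeboronation (CuI cat., 1,10-phenanthroline, KI, MeOH/H2O, air) would give methyl 2-(2-fluoro-5-iodo-3-methoxyphenyl)acetate F5. Base-free Stille coupling with allyltributylstannane (Pd(PPh3)4, toluene, 90 °C) would come back to the route at compound 4.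

**Further compounds**
F1 | step 9 | (1S,2R)-2-(5-allyl-2-fluoro-3-methoxyphenyl)-1-[3-methoxy-4-(methoxymethoxy)phenyl]-3-(trityloxy)propan-1-ol | C(c1ccccc1)(c1ccccc1)(c1ccccc1)OC[C@@H](c1cc(CC=C)cc(OC)c1F)[C@H](O)c1ccc(OCOC)c(OC)c1
F2 | step 9 | (2S,3R)-5-allyl-7-methoxy-2-[3-methoxy-4-(methoxymethoxy)phenyl]-3-[(trityloxy)methyl]-2,3-dihydro-1-benzofuran | C(c1ccccc1)(c1ccccc1)(c1ccccc1)OC[C@H]2c3cc(CC=C)cc(OC)c3O[C@@H]2c4ccc(OCOC)c(OC)c4
F3 | step 9 | [(2S,3R)-5-allyl-7-methoxy-2-[3-methoxy-4-(methoxymethoxy)phenyl]-2,3-dihydro-1-benzofuran-3-yl]methanol | OC[C@H]2c3cc(CC=C)cc(OC)c3O[C@@H]2c4ccc(OCOC)c(OC)c4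
F4 | step 8 | (2R,3S)-2-(5-allyl-2-fluoro-3-methoxyphenyl)-3-hydroxy-3-[3-methoxy-4-(methoxymethoxy)phenyl]propyl 4-methylbenzenesulfonate | Cc1ccc(cc1)S(=O)(=O)OC[C@@H](c2cc(CC=C)cc(OC)c2F)[C@H](O)c3ccc(OCOC)c(OC)c3
F5 | step 2 | methyl 2-(2-fluoro-5-iodo-3-methoxyphenyl)acetate | COC(=O)Cc1cc(I)cc(OC)c1F
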